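**Plan**

Locants: C1 bears ring C, C2 OH, C3 CHO, C7 OH, C8 OMe; ring A is C4a/C5–C8/C8a and ring B is C1–C4/C4a/C8a. Bonds are cut in the order C3–CHO, C1–C2 (opens ring B), C3=C4, C8a–C1.
Enabling feature: C2 of ring B carries oxygen and is bonded to C1, the ring B carbon that bears ring C. In the open form C1 is a diarylmethane CH2 that can give up a hydrogen, and C2 is a ketene carbon onto which C1 can close.
Forward: rings A and C are bought as arenes and joined through C1 by cross-coupling. C4 is the formyl carbon, and C3 and C2 come from Meldrum's acid. Ring B is the only ring made, and it forms in the pyrolysis.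
Endgame: C3 of a 2-naphthol is a poor nucleophile, because attack there breaks the aromaticity of both rings. The formyl group therefore enters by directed lithiation of the C2 O-MOM ether, and both hydroxyl groups are released afterwards.
Stereochemistry: the target has no stereocentre, and ring C has no ortho substituent to lock the C1–aryl axis, so nothing needs control.

Key step: step 7

Remark: locants in the running text follow the 1-aryl-2-naphthol numbering above, while the systematic names of the naphthalene-2-carbaldehydes use their own IUPAC locants.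

**Step 1**
Reactants: 1 2-methoxybenzene-1,3-diol
Product: 3 2,4-dihydroxy-3-methoxybenzaldehyde, via aryl iminium chloride 2 (not isolated)
Conditions: POCl3, DMF, MeCN, −15 °C → rt; then H2O, 50 °C
Reagents that add atoms: N,N-dimethylformamide CN(C)C=O; water O
Why: In this Vilsmeier–Haack formylation the chloroiminium ion attacks the position ortho to one hydroxyl and para to the other (the two such sites are equivalent by symmetry), the cationic salt 2 resists a second attack, and warm water hydrolyses it to the aldehyde.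

**Step 2**
Reactants: 3 2,4-dihydroxy-3-methoxybenzaldehyde
Product: 4 4-[(tert-butyldimethylsilyl)oxy]-2-hydroxy-3-methoxybenzaldehyde
Conditions: TBSCl (1.05 equiv), imidazole, CH2Cl2, 0 °C
Reagents that add atoms: tert-butyldimethylsilyl chloride CC(C)(C)[Si](C)(C)Cl
Why: This is a chemoselective phenol silylation, because the 2-hydroxyl is hydrogen-bonded to the formyl oxygen and flanked on both sides, so the freer and more acidic 4-hydroxyl should react first, as is usual for 2,4-dihydroxybenzaldehydes.

**Step 3**
Reactants: 4 4-[(tert-butyldimethylsilyl)oxy]-2-hydroxy-3-methoxybenzaldehyde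
Product: 5 3-[(tert-butyldimethylsilyl)oxy]-6-formyl-2-methoxyphenyl trifluoromethanesulfonate
Conditions: Tf2O, pyridine, CH2Cl2, 0 °C → rt
Reagents that add atoms: trifluoromethanesulfonic anhydride FC(F)(F)S(=O)(=O)OS(=O)(=O)C(F)(F)F
Why: O-Triflation of a phenol set between a formyl and a methoxy group is routine for o-vanillin-type salicylaldehydes, and the silyl ether and the aldehyde are inert to the reagent pair.

**Step 4**
Reactants: 6 4-(chloromethyl)-1,2-dimethoxybenzene
Product: 7 (3,4-dimethoxybenzyl)zinc chloride, kept as a titrated THF solution containing LiCl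
Conditions: Zn dust, LiCl, THF, 25 °C
Reagents that add atoms: zinc [Zn]
Why: LiCl-promoted direct insertion of zinc into a benzylic chloride runs at room temperature, tolerates aryl methyl ethers, forms little Wurtz dimer and gives a storable solution.

**Step 5**
Reactants: 5 3-[(tert-butyldimethylsilyl)oxy]-6-formyl-2-methoxyphenyl trifluoromethanesulfonate; 7 (3,4-dimethoxybenzyl)zinc chloride
Product: 8 4-[(tert-butyldimethylsilyl)oxy]-2-[(3,4-dimethoxyphenyl)methyl]-3-methoxybenzaldehyde
Conditions: Pd(OAc)2 (2 mol %), SPhos (4 mol %), THF, 25 °C, slow addition of 7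
Reagents that add atoms: none
Why: In this Negishi cross-coupling the ortho formyl group activates the triflate towards oxidative addition, the bulky biarylphosphine copes with the two ortho substituents, and a low standing concentration of 7 favours coupling over addition to the aldehyde.

**Step 6**
Reactants: 8 4-[(tert-butyldimethylsilyl)oxy]-2-[(3,4-dimethoxyphenyl)methyl]-3-methoxybenzaldehyde; 9 Meldrum's acid (2,2-dimethyl-1,3-dioxane-4,6-dione)
Product: 10 5-({4-[(tert-butyldimethylsilyl)oxy]-2-[(3,4-dimethoxyphenyl)methyl]-3-methoxyphenyl}methylidene)-2,2-dimethyl-1,3-dioxane-4,6-dione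
Conditions: pyrrolidine, AcOH (10 mol % each), 4 Å MS, toluene, rt → 40 °C
Reagents that add atoms: none
Why: This Knoevenagel condensation runs through the iminium ion of the aldehyde, the very acidic methylene of 9 condenses under almost neutral amine-salt catalysis that spares the aryl silyl ether, and the push-pull product should be purified by crystallisation.

**Step 7**
Reactants: 10 5-({4-[(tert-butyldimethylsilyl)oxy]-2-[(3,4-dimethoxyphenyl)methyl]-3-methoxyphenyl}methylidene)-2,2-dimethyl-1,3-dioxane-4,6-dione
Product: 14 7-[(tert-butyldimethylsilyl)oxy]-1-(3,4-dimethoxyphenyl)-8-methoxynaphthalen-2-ol, via methyleneketene 11 (not isolated), via dienylketene 12 (not isolated), via naphthalenone 13 (not isolated)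
Conditions: flash vacuum pyrolysis, inlet 180–200 °C, quartz tube 575 °C, 0.001 Torr, trap −196 °C
Reagents that add atoms: none
Why: In the hot tube the dioxanedione ring of 10 fragments by cycloreversion, losing acetone and CO2 and leaving the arylmethyleneketene 11 (C4=C3=C2=O). A [1,5]-hydrogen shift then carries one doubly benzylic hydrogen from the C1 methylene to the central cumulene carbon C3 and gives the ortho-quinodimethane dienylketene 12. Ring B closes by a thermal disrotatory 6π-electrocyclisation in which C1 bonds to the ketene carbon C2, forming the six-membered 1H-naphthalen-2-one 13, and enolisation restores aromaticity to give 14. This is the known flash vacuum pyrolysis of ortho-alkylbenzylidene Meldrum's acid derivatives to 2-naphthols, and it leaves no stereocentre because C1 of 13 becomes planar on enolisation. The selectivity needed is the choice of hydrogen donor, and it is secured because the other ortho position of ring A carries only an sp2 C–H and all methoxy groups lie out of reach, so only the C1 methylene stands in a 1,5-relationship to C3 and only a six-membered ring can form. Unimolecular gas-phase conditions suppress ketene dimerisation, a furnace held below 600 °C limits decarbonylation of 11 to the arylalkyne, and the silyl ether raises volatility without offering a low-energy fragmentation path.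

**Step 8**
Reactants: 14 7-[(tert-butyldimethylsilyl)oxy]-1-(3,4-dimethoxyphenyl)-8-methoxynaphthalen-2-ol
Product: 15 7-[(tert-butyldimethylsilyl)oxy]-1-(3,4-dimethoxyphenyl)-8-methoxy-2-(methoxymethoxy)naphthalene
Conditions: MOMCl, iPr2NEt, CH2Cl2, 0 °C → rt
Reagents that add atoms: chloromethyl methyl ether COCCl
Why: O-Alkylation of the naphthol under amine base is routine for hindered 1-aryl-2-naphthols such as binaphthols, leaves the silyl ether alone and installs the group that will direct metalation.

**Step 9**
Reactants: 15 7-[(tert-butyldimethylsilyl)oxy]-1-(3,4-dimethoxyphenyl)-8-methoxy-2-(methoxymethoxy)naphthalene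
Product: 18 6-[(tert-butyldimethylsilyl)oxy]-4-(3,4-dimethoxyphenyl)-5-methoxy-3-(methoxymethoxy)naphthalene-2-carbaldehyde, via 3-lithionaphthalene 16 (not isolated), via lithium hemiaminal alkoxide 17 (not isolated)
Conditions: n-BuLi, TMEDA, THF, −78 → 0 °C; DMF, −78 °C → rt; aq NH4Cl
Reagents that add atoms: N,N-dimethylformamide CN(C)C=O
Why: In this directed ortho-metalation and DMF formylation the chelating OMOM group steers lithium to C3, its only free ortho position, as in the 3-functionalisation of MOM-protected binaphthols, whereas the bulky silyloxy group does not direct and the methoxy groups of ring C are weaker directors.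

**Step 10**
Reactants: 18 6-[(tert-butyldimethylsilyl)oxy]-4-(3,4-dimethoxyphenyl)-5-methoxy-3-(methoxymethoxy)naphthalene-2-carbaldehyde
Product: 20 vitrofolal B, via 7-hydroxy MOM ether 19 (not isolated)
Conditions: Bu4NF, THF, 0 °C; then 3 M aq HCl, 50 °C
Reagents that add atoms: none
Why: Fluoride-induced desilylation of the aryl silyl ether is followed in the same flask by acid hydrolysis of the MOM acetal, which is favoured by the hydrogen bond that forms between the C2 hydroxyl and the C3 formyl group, and neither reagent touches the methyl ethers or the aldehyde.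

**Compound list**

1 | 2-methoxybenzene-1,3-diol (2-methoxyresorcinol) | COc1c(O)cccc1O | starting material
2 | [(2,4-dihydroxy-3-methoxyphenyl)methylidene]dimethylammonium chloride | C[N+](C)=Cc1ccc(O)c(OC)c1O.[Cl-] | intermediate
3 | 2,4-dihydroxy-3-methoxybenzaldehyde | O=Cc1ccc(O)c(OC)c1O | intermediate
4 | 4-[(tert-butyldimethylsilyl)oxy]-2-hydroxy-3-methoxybenzaldehyde | O=Cc1ccc(O[Si](C)(C)C(C)(C)C)c(OC)c1O | intermediate
5 | 3-[(tert-butyldimethylsilyl)oxy]-6-formyl-2-methoxyphenyl trifluoromethanesulfonate | O=Cc1ccc(O[Si](C)(C)C(C)(C)C)c(OC)c1OS(=O)(=O)C(F)(F)F | intermediate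
6 | 4-(chloromethyl)-1,2-dimethoxybenzene (3,4-dimethoxybenzyl chloride) | COc1ccc(CCl)cc1OC | starting material
7 | (3,4-dimethoxybenzyl)zinc chloride (THF solution with LiCl) | COc1ccc(C[Zn]Cl)cc1OC | intermediate
8 | 4-[(tert-butyldimethylsilyl)oxy]-2-[(3,4-dimethoxyphenyl)methyl]-3-methoxybenzaldehyde | O=Cc1ccc(O[Si](C)(C)C(C)(C)C)c(OC)c1Cc1ccc(OC)c(OC)c1 | intermediate
9 | Meldrum's acid (2,2-dimethyl-1,3-dioxane-4,6-dione) | CC1(C)OC(=O)CC(=O)O1 | starting material
10 | 5-({4-[(tert-butyldimethylsilyl)oxy]-2-[(3,4-dimethoxyphenyl)methyl]-3-methoxyphenyl}methylidene)-2,2-dimethyl-1,3-dioxane-4,6-dione | CC1(C)OC(=O)C(=Cc2ccc(O[Si](C)(C)C(C)(C)C)c(OC)c2Cc2ccc(OC)c(OC)c2)C(=O)O1 | intermediate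
11 | 3-{4-[(tert-butyldimethylsilyl)oxy]-2-[(3,4-dimethoxyphenyl)methyl]-3-methoxyphenyl}propa-1,2-dien-1-one (methyleneketene) | O=C=C=Cc1ccc(O[Si](C)(C)C(C)(C)C)c(OC)c1Cc1ccc(OC)c(OC)c1 | intermediate
12 | ortho-quinodimethane dienylketene: ring A dearomatised, exocyclic C4a=C4H–C3H=C2=O with the ketene arm turned towards C1, exocyclic C8a=C1H(3,4-dimethoxyphenyl) drawn with the aryl group outward | O=C=C/C=C1/C=CC(O[Si](C)(C)C(C)(C)C)=C(OC)/C1=C\c1ccc(OC)c(OC)c1 | intermediate
13 | 7-[(tert-butyldimethylsilyl)oxy]-1-(3,4-dimethoxyphenyl)-8-methoxy-1H-naphthalen-2-one (racemic, transient) | O=C1C=Cc2ccc(O[Si](C)(C)C(C)(C)C)c(OC)c2C1c1ccc(OC)c(OC)c1 | intermediate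
14 | 7-[(tert-butyldimethylsilyl)oxy]-1-(3,4-dimethoxyphenyl)-8-methoxynaphthalen-2-ol | COc1ccc(-c2c(O)ccc3ccc(O[Si](C)(C)C(C)(C)C)c(OC)c23)cc1OC | intermediate
15 | 7-[(tert-butyldimethylsilyl)oxy]-1-(3,4-dimethoxyphenyl)-8-methoxy-2-(methoxymethoxy)naphthalene | COCOc1ccc2ccc(O[Si](C)(C)C(C)(C)C)c(OC)c2c1-c1ccc(OC)c(OC)c1 | intermediate
16 | 3-lithio derivative of 15 | [Li]c1cc2ccc(O[Si](C)(C)C(C)(C)C)c(OC)c2c(-c2ccc(OC)c(OC)c2)c1OCOC | intermediate
17 | lithium (dimethylamino)(aryl)methoxide formed from 16 and DMF (racemic, transient) | [Li]OC(N(C)C)c1cc2ccc(O[Si](C)(C)C(C)(C)C)c(OC)c2c(-c2ccc(OC)c(OC)c2)c1OCOC | intermediate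
18 | 6-[(tert-butyldimethylsilyl)oxy]-4-(3,4-dimethoxyphenyl)-5-methoxy-3-(methoxymethoxy)naphthalene-2-carbaldehyde | O=Cc1cc2ccc(O[Si](C)(C)C(C)(C)C)c(OC)c2c(-c2ccc(OC)c(OC)c2)c1OCOC | intermediate
19 | 4-(3,4-dimethoxyphenyl)-6-hydroxy-5-methoxy-3-(methoxymethoxy)naphthalene-2-carbaldehyde | O=Cc1cc2ccc(O)c(OC)c2c(-c2ccc(OC)c(OC)c2)c1OCOC | intermediate
20 | vitrofolal B, 4-(3,4-dimethoxyphenyl)-3,6-dihydroxy-5-methoxynaphthalene-2-carbaldehyde | COc1ccc(-c2c(O)c(C=O)cc3ccc(O)c(OC)c23)cc1OC | target

**Step count**

Total steps: 10. Longest linear sequence: 9 (steps 1–3 and 5–10, from 1 to 20). Step 4 is a one-step side branch.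

**Steps most likely to fail**

Step 7. Compound 10 has a molecular mass above 540, so it may break down in the melt in the inlet before it evaporates. The ketene would then form in the condensed phase and be lost to oligomerisation.

The fallback sets out from 5 and postpones ring C, so that a much lighter substrate is pyrolysed and the C1–ring C bond is made by cross-coupling.
- Negishi methylation of 5 with MeZnCl (Pd(OAc)2, SPhos, THF) would give 4-[(tert-butyldimethylsilyl)oxy]-3-methoxy-2-methylbenzaldehyde F1.
- Knoevenagel condensation with 9 would give 5-({4-[(tert-butyldimethylsilyl)oxy]-3-methoxy-2-methylphenyl}methylidene)-2,2-dimethyl-1,3-dioxane-4,6-dione F2. It is lighter than 10 by 136 mass units and is the parent ortho-tolyl case of the pyrolysis.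
- Its pyrolysis would give 7-[(tert-butyldimethylsilyl)oxy]-8-methoxynaphthalen-2-ol F3.
- NBS in MeCN at low temperature should brominate the most activated position, giving 1-bromo-7-[(tert-butyldimethylsilyl)oxy]-8-methoxynaphthalen-2-ol F4.
- Suzuki–Miyaura coupling with (3,4-dimethoxyphenyl)boronic acid (Pd(OAc)2, SPhos, K3PO4, toluene) comes back to the route at 14.

Step 5. Uncatalysed 1,2-addition of the benzylic zinc reagent to the formyl group may outrun a coupling that is slowed by the two ortho substituents.

The fallback sets out from 5 and masks the aldehyde first.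
- HC(OMe)3 with catalytic TsOH in MeOH would give 3-[(tert-butyldimethylsilyl)oxy]-6-(dimethoxymethyl)-2-methoxyphenyl trifluoromethanesulfonate F5.
- Coupling with 7 under Pd(OAc)2/SPhos can now be run warm and with excess zinc reagent. It would give tert-butyl{4-(dimethoxymethyl)-3-[(3,4-dimethoxyphenyl)methyl]-2-methoxyphenoxy}dimethylsilane F6.
- Brief treatment with dilute aqueous HCl in THF comes back to the route at 8.

Step 9. Metalation may take place on ring C, or butyllithium may attack silicon with loss of the protecting group.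

The fallback sets out from 14. It replaces the external formylation by an intramolecular carbamoyl transfer, which needs only an amide base.
- Et2NCOCl and NaH in THF would give 7-[(tert-butyldimethylsilyl)oxy]-1-(3,4-dimethoxyphenyl)-8-methoxynaphthalen-2-yl N,N-diethylcarbamate F7.
- LiN(iPr)2 in THF, −78 °C → rt, should trigger the anionic ortho-Fries rearrangement to C3, the only free ortho site. The product would be 6-[(tert-butyldimethylsilyl)oxy]-4-(3,4-dimethoxyphenyl)-N,N-diethyl-3-hydroxy-5-methoxynaphthalene-2-carboxamide F8.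
- Excess Cp2Zr(H)Cl in THF would reduce the tertiary amide to 6-[(tert-butyldimethylsilyl)oxy]-4-(3,4-dimethoxyphenyl)-3-hydroxy-5-methoxynaphthalene-2-carbaldehyde F9.
- Bu4NF in THF comes back to the route at 20.

**Further compounds**

F1 | step 7 | 4-[(tert-butyldimethylsilyl)oxy]-3-methoxy-2-methylbenzaldehyde | O=Cc1ccc(O[Si](C)(C)C(C)(C)C)c(OC)c1C
F2 | step 7 | 5-({4-[(tert-butyldimethylsilyl)oxy]-3-methoxy-2-methylphenyl}methylidene)-2,2-dimethyl-1,3-dioxane-4,6-dione | CC1(C)OC(=O)C(=Cc2ccc(O[Si](C)(C)C(C)(C)C)c(OC)c2C)C(=O)O1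
F3 | step 7 | 7-[(tert-butyldimethylsilyl)oxy]-8-methoxynaphthalen-2-ol | COc1c(O[Si](C)(C)C(C)(C)C)ccc2ccc(O)cc12
F4 | step 7 | 1-bromo-7-[(tert-butyldimethylsilyl)oxy]-8-methoxynaphthalen-2-ol | COc1c(O[Si](C)(C)C(C)(C)C)ccc2ccc(O)c(Br)c12
F5 | step 5 | 3-[(tert-butyldimethylsilyl)oxy]-6-(dimethoxymethyl)-2-methoxyphenyl trifluoromethanesulfonate | COC(OC)c1ccc(O[Si](C)(C)C(C)(C)C)c(OC)c1OS(=O)(=O)C(F)(F)F
F6 | step 5 | tert-butyl{4-(dimethoxymethyl)-3-[(3,4-dimethoxyphenyl)methyl]-2-methoxyphenoxy}dimethylsilane | COC(OC)c1ccc(O[Si](C)(C)C(C)(C)C)c(OC)c1Cc1ccc(OC)c(OC)c1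
F7 | step 9 | 7-[(tert-butyldimethylsilyl)oxy]-1-(3,4-dimethoxyphenyl)-8-methoxynaphthalen-2-yl N,N-diethylcarbamate | CCN(CC)C(=O)Oc1ccc2ccc(O[Si](C)(C)C(C)(C)C)c(OC)c2c1-c1ccc(OC)c(OC)c1
F8 | step 9 | 6-[(tert-butyldimethylsilyl)oxy]-4-(3,4-dimethoxyphenyl)-N,N-diethyl-3-hydroxy-5-methoxynaphthalene-2-carboxamide | CCN(CC)C(=O)c1cc2ccc(O[Si](C)(C)C(C)(C)C)c(OC)c2c(-c2ccc(OC)c(OC)c2)c1O
F9 | step 9 | 6-[(tert-butyldimethylsilyl)oxy]-4-(3,4-dimethoxyphenyl)-3-hydroxy-5-methoxynaphthalene-2-carbaldehyde | O=Cc1cc2ccc(O[Si](C)(C)C(C)(C)C)c(OC)c2c(-c2ccc(OC)c(OC)c2)c1O
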